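| flask | first end groups | second end groups | remark | time |
|---|---|---|---|---|
| cedar | 10 mM | 9.9 mM | run made earlier |  |
| larch | 18 mM | 9.9 mM | run made earlier |  |
| birch | 29 mM | 9.9 mM | run made earlier |  |
| zeta | 11 mM | 9.90 mM |  | 8.0 d |
| beta | 30 mM | 9.90 mM |  | 8.0 d |

| run | time / d | links / % | first end groups / % |
|---|---|---|---|
| cedar | 0.333 | 85.0 | 15.0 |
| cedar | 0.625 | 85.2 | 13.1 |
| cedar | 1.04 | 85.1 | 13.6 |
| cedar | 2.00 | 84.4 | 13.9 |
| cedar | 4.00 | 81.6 | 14.7 |
| larch | 0.333 | 50.9 | 49.0 |
| larch | 1.04 | 52.6 | 47.4 |
| larch | 1.67 | 51.8 | 48.0 |
| larch | 3.00 | 51.9 | 49.2 |
| larch | 4.00 | 48.8 | 47.3 |
| birch | 0.833 | 33.8 | 66.9 |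
| birch | 1.67 | 32.7 | 65.0 |
| birch | 2.50 | 32.5 | 65.0 |
| birch | 3.00 | 31.1 | 68.6 |
| birch | 4.00 | 31.4 | 64.8 |

(scatter of a reading: 1 percentage point)

1. which of the two ends with the longer chains by the average number of monomer units in a chain (unreacted monomers counted as chains of one) ("neither" if they lie within 10%) (zeta / beta / neither)
2. average number of monomer units in a chain (unreacted monomers counted as chains of one) at the end, zeta
3. average number of monomer units in a chain (unreacted monomers counted as chains of one) at the end, beta

- each molecule carries two end groups: a chain counts once for every two ends that are left, dead ends included; the units are half of the end groups of the two monomers charged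
- what may be going on: links -> over-reaction product; first end groups + second end groups -> links + released group; second end groups -> decomposed reagent
- a link that another step uses up counts as cut, two dead ends; so do two ends of one kind that react with each other

**Slow fading.** Slowness is the easy part of these flasks. In cedar the links stand at 85.0% after 0.333 d and at 81.6% after 4.00 d, which reads as a fading of 0.0111 d⁻¹. The lifetime this implies is longer than the 8.0 d you plan, and on that reading 91.5% of the links survive that time.

**Early split.** If second end groups either join first end groups or decompose on their own, divide the two rates and time drops out. In cedar, 9.9 mM of second end groups made 10 mM × 85.0% of links, so a reading of 1.40 mM was lost, with the scatter of 1 percentage point on each reading. Dividing that loss by the logarithm of first end groups charged over first end groups left gives a reading of 0.738 mM. This is the loss constant, the c(first end groups) at which a second end group is as likely to decompose as to link, a selectivity factor in concentration units.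

**Choosing the charge.** Second end groups are the limiting reagent in both flasks. Second ends charged equal first ends used plus the loss constant times that logarithm. Repeated substitution into this balance leaves c(first end groups) at 2.28 mM in zeta and 20.4 mM in beta. Length is ends charged over ends left, which gives 4.22 for zeta and 1.79 for beta. Zeta's chains are longer than beta's, so you charge 11 mM.

**The forecast.** Its grounds are “Some second ends are lost, and the loss grows as the first ends run short”. It names zeta, with 4.2 and 1.78.

**The result.** The flasks give zeta, with 4.46 for zeta and 1.80 for beta.

    links → over-reaction product (k = 7.40 × 10⁻⁶ min⁻¹)
    first end groups + second end groups → links + released group (k = 13.0 L mol⁻¹ min⁻¹)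
    second end groups → decomposed reagent (k = 0.00860 min⁻¹)

**The neighbour.** Take zeta again, but with 44 mM of first end groups. The loss constant 0.738 mM leaves c(first end groups) at 34.3 mM, and so puts 0.184 mM of second end groups into decomposition, where this flask shows 0.165 mM of decomposed reagent. With the same surviving share, the reckoning gives links at 20.2% of the first end groups charged, and this flask shows 20.3%. Ends charged over ends left then gives 1.49, and this flask gives 1.50.

Readings and results are calculated on assumed constants; scatter was added.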